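## The problem

The target (CNP0289810.2) is a germacranolide. Its ten-membered carbocycle (C1–C10) carries two trans-trisubstituted epoxides (C1–C10 and C4–C5, with methyl groups on C10 and C4), a butenolide fused across C6–C7 (lactone oxygen on C6, C7=C11, C12 the carbonyl, C13 an acetoxymethyl group on C11), and an (S)-2-methylglycidate on the C8 oxygen. A synthesis has to close a ten-membered ring against entropy and transannular strain, and both ring alkenes that precede the epoxides must be E, because only an E alkene gives a trans epoxide. The core has six stereocentres (C1, C10, C4, C5, C6, C8) and the side chain one. The glycidate centre can be bought and C8 is the natural source of absolute configuration. C6 lies 1,3-syn to C8 across the trigonal C7 and can be set from C8 by a chelated hydride reduction. C4/C5 stand threo to the C6 oxygen, which is what peripheral epoxidation of an allylic C6–O system gives under A(1,3) control (reduction of an α,β-epoxy ketone normally gives the erythro relation), and C1/C10 follow from the ring conformation. The epoxides do not survive acid or strong nucleophiles, the glycidate and the allylic acetate do not survive hydroxide or hydride, the butenolide has acidic γ-hydrogens at C6 and beside C8, and every (E,E)-cyclodeca-1,5-diene on the way can undergo Cope rearrangement on heating or transannular cyclisation with acid. The feature that opens a short way to the ring is the 1,5-relation of the alkenes behind the two epoxides: C1=C10 and C4=C5 are joined by the C2–C3 ethano bridge, carry their methyl groups at C10 and C4, and C5 adjoins the oxygenated C6. That is the pattern left when the bicyclo[2.2.0]hexane core of a 1-methylcyclobutene/3-methylcyclohexenone photoadduct (C1–C4 central bond, C2–C3 and C5–C10 bridges) loses its C1–C4 and C5–C10 σ bonds.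

## Retrosynthesis

**23 ⇒ 22.** The four C–O bonds of the two ring oxiranes are cut last. Epoxidising the C4=C5 enone earlier and then reducing C6 would lead to the erythro epoxy alcohol, whereas the target is threo. The oxiranes would also not survive the enolate, hydride and fluoride steps. Triene 22 is simpler by four stereocentres. The forward step needs a neutral electrophilic oxidant that attacks both E alkenes from their outer faces and leaves the electron-poor butenolide alkene alone.

**22 ⇒ 18 + 20.** The acyl C–O bond at O8 is cut. The glycidate is the most fragile ester and is therefore attached as late as the epoxidation allows. Alcohol 18 and the carboxylate salt 20 (from commercial ester 19) are both simple, and the coupling must not use a base strong enough to remove the γ-hydrogen at C6.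

**18 ⇒ 16 (⇒ 15).** The lactone C12–O6 bond and the C6–H bond are cut, which leads back to the (Z)-γ-keto enoate 16 with a free C8 hydroxyl. With C7 already trigonal, only O6 can reach C12 and the O8/C6=O chelate is flat, so one hydride addition sets C6 from C8. Had C6 been reduced while C7 was still tetrahedral, O6 and O8 could both lactonise and no clean chelate model would exist. Alcohol 16 comes from silyl ether 15.

**15 ⇒ 10 + 12.** The C7=C11 bond is cut by an aldol condensation. C7 is the only enolisable position of dienone 10, and keto ester 12 (from 11) brings C11, C12 and C13 with the acetate already in place, so no protecting-group exchange at C13 is needed later. The forward reaction has to give the Z alkene (ester on the side of C6).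

**10 ⇒ 8.** Only the geometry of the conjugated C4=C5 changes. A conjugate addition–elimination through stannyl ketone 9 does this at low temperature, which the heat-sensitive (E,E)-dienone 10 requires.

**8 ⇒ 7 (key disconnection).** The C1=C10 and C4=C5 π bonds are traded for the C1–C4 and C5–C10 σ bonds of tricycle 7. Compared with any cut that closes the ring by forming one bond, this makes the ten-membered ring by opening a strained six-membered ring, needs no dilution and no activating groups, and leaves the C6 ketone as the handle for the butenolide. The forward reaction must cleave C5–C10 and not C2–C3, and must give E geometry at the unconjugated C1=C10.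

**7 ⇒ 4 + 6.** The C1–C10 and C4–C5 σ bonds of the central cyclobutane are cut by an enone–alkene [2+2] photocycloaddition. Both partners are small rings. 1-Methylcyclobutene 6 comes from 5 in one step. Enone 4 holds the only stereocentre that survives the ring expansion.

**4 ⇒ 3 ⇒ 2 ⇒ 1.** The C=C bond of enone 4 is cut by an intramolecular aldol condensation of the achiral diketone 3. A chiral amine catalyst chooses between its two enantiotopic acetonyl arms, so C8 is set by catalysis and no resolution is needed. Diketone 3 comes from silyl ether 2 of the commercial dienol 1 by oxidation of both terminal alkenes.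

## Roads not taken

**Alternative 1:** The C2–C3 bond and the lactone C–O bond are cut together. In the forward step Pd(PPh3)4 (zerovalent palladium) would ionise an isopropenyl epoxide in the open-chain precursor to a π-allyl complex and an alkoxide. A bis-sulfonyl carbanion would close the ten-membered ring at C3, and the C6 alkoxide would lactonise onto a cis ester to give the bis-sulfone butenolide A1.
- Merits: ring and butenolide form in one neutral, low-temperature step. C6 and C8 are set beforehand in an open chain. No thermal step threatens a Cope rearrangement.
- Weak points: the ring closes by bond formation with a bulky nucleophile and needs high dilution. The syn/anti equilibrium of the π-allyl unit decides the C4=C5 geometry, and attack at C5 would give an eight-membered ring. Both sulfonyl groups must later be removed reductively from a molecule with an allylic lactone C–O bond and a reducible butenolide.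
- Comparison: this road is better in that A1 already carries the butenolide, the C6 centre and an E alkene at C4=C5, none of which the chosen plan has at the ring-forming stage. The chosen plan sets against this a ring made from two small rings without dilution, no desulfonylation, and a far shorter precursor.

**Alternative 2:** The ring is traced back to a trans-1,2-dialkenylcyclohexanol made from isopulegol. Its potassium alkoxide (KH, 18-crown-6) would undergo an anionic oxy-Cope rearrangement that forms C8–C9, breaks the ring bond at the carbinol carbon and gives the ten-membered ketone A2, with E geometry at C1=C10, the C8 tert-butyl ether set in the chair transition state and C4/C5 already oxygenated as an acetonide.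
- Merits: this is the most thoroughly proven ring expansion to germacranes. It runs at low temperature, the chirality comes from the pool, and it avoids the enone geometry problem because C4 and C5 never pass through an alkene.
- Weak points: C8 depends on the enol ether geometry and on chair-versus-boat selection. The tert-butyl ether and the acetonide both need acid for removal, close to acid-sensitive alkenes or epoxides. Turning the C4,C5 diol into the trans epoxide needs selective activation with inversion next to C6. The rearrangement substrate takes many steps to build.
- Comparison: for reliability of the ring-forming step and for C4/C5 this road is at least as good as the chosen one. The chosen plan sets against it a ring precursor reached in five steps, a single catalytically set stereocentre, and no acid-labile protecting groups, at the cost of one geometry correction.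

**Alternative 3:** The C1–C2 bond is cut. 9-BBN would hydroborate the vinyl group of a vinyl epoxide, and the C2 alkylborane would couple with a C1 vinyl iodide (Pd(dppf)Cl2, AsPh3, Cs2CO3) to close the ring and give the epoxy butenolide A3.
- Merits: the C1=C10 geometry is fixed in the vinyl iodide. The 4,5-epoxide, C6, C8 and the butenolide are all set in an open chain, so the endgame after ring closure is the shortest of all four roads.
- Weak points: ten-membered rings are poor cases for B-alkyl Suzuki macrocyclisation (strained palladacycle, β-hydride elimination, high dilution). Hydroboration beside a vinyl epoxide competes with epoxide opening and with reduction of the butenolide. Cs2CO3 meets the acidic γ-hydrogen at C6. The linear precursor is long.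
- Comparison: this road is better in endgame economy and in the certainty of the C4–C6 stereotriad. The chosen plan sets against it a ring-forming reaction type that is known on this very ring skeleton and that involves no macrocyclisation.

Key step: step 6

Remark (assumption): the quinine-derived primary amine of step 3 is taken to give the (S)-enone 4; if the sense of induction proves opposite, the quinidine-derived pseudoenantiomer is used instead.

Remark (numbering): ring positions are given in germacrane numbering (C1–C10 ring, C11–C13 butenolide carbons) unless a systematic name is written out. C6 is R by the CIP rules in 17, 18 and 22 and S in 23 only because C5 gains an oxygen; its geometry does not change.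

## Route

Step 1
Reactants: 1 hepta-1,6-dien-4-ol
Product: 2 tert-butyl(hepta-1,6-dien-4-yloxy)dimethylsilane
Conditions: TBSCl, imidazole, DMF, rt
Reagents that add atoms: tert-butyldimethylsilyl chloride (CC(C)(C)[Si](C)(C)Cl)
Why: Silylation of the secondary alcohol through the N-silylimidazolium ion; the carbinol carbon stays on a mirror plane, so nothing stereochemical is decided yet.

Step 2
Reactants: 2 tert-butyl(hepta-1,6-dien-4-yloxy)dimethylsilane
Product: 3 4-[(tert-butyldimethylsilyl)oxy]heptane-2,6-dione
Conditions: PdCl2 (10 mol %), CuCl, O2 (1 atm), DMF/H2O (7:1), rt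
Reagents that add atoms: water (O)
Why: Tsuji–Wacker oxidation; Markovnikov hydroxypalladation turns each terminal alkene into a methyl ketone. The diketone is still achiral, which is what the desymmetrising step 3 needs.

Step 3
Reactants: 3 4-[(tert-butyldimethylsilyl)oxy]heptane-2,6-dione
Product: 4 (S)-5-[(tert-butyldimethylsilyl)oxy]-3-methylcyclohex-2-en-1-one
Conditions: 9-amino-9-deoxy-epi-quinine (20 mol %), AcOH (60 mol %), PhMe, −15 °C
Reagents that add atoms: none
Why: Primary-amine-catalysed intramolecular aldol condensation (Hajos–Parrish-type desymmetrisation of a 4-substituted heptane-2,6-dione): the enamine of one acetonyl arm adds to the other ketone and water is lost. The chiral ammonium salt chooses between the enantiotopic arms and so sets C8 (S, see remark).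

Step 4
Reactants: 5 methylenecyclobutane
Product: 6 1-methylcyclobutene
Conditions: Na/Al2O3 (cat.), neat, 25 °C; fractional distillation
Reagents that add atoms: none
Why: Base-catalysed prototropic alkene isomerisation; the endocyclic trisubstituted alkene is the favoured isomer and is separated by distillation.

Step 5
Reactants: 4 (S)-5-[(tert-butyldimethylsilyl)oxy]-3-methylcyclohex-2-en-1-one; 6 1-methylcyclobutene
Product: 7 cis,anti,cis-(9S)-9-[(tert-butyldimethylsilyl)oxy]-1,5-dimethyltricyclo[4.4.0.0(2,5)]decan-7-one (outer cyclobutane on the ring face opposite to the silyloxy group)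
Conditions: hν (Hg lamp, uranium-glass filter), 6 (8 equiv), CH2Cl2, −40 °C; then basic Al2O3, Et2O, rt
Reagents that add atoms: none
Why: Enone–alkene [2+2] photocycloaddition through the enone triplet and a 1,4-biradical; the head-to-head union in which the two methyl-bearing carbons are not bonded is the regiochemistry known for 3-methylcyclohexenones with 1-methylcyclobutene, and exo approach gives the anti adduct. Basic alumina epimerises any trans-fused ketone at C5 to the cis-fused one. The four new stereocentres are erased in step 6, so the face chosen relative to C8 does not affect the route.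

Step 6
Reactants: 7 cis,anti,cis-(9S)-9-[(tert-butyldimethylsilyl)oxy]-1,5-dimethyltricyclo[4.4.0.0(2,5)]decan-7-one
Product: 8 (2Z,6E,9S)-9-[(tert-butyldimethylsilyl)oxy]-3,7-dimethylcyclodeca-2,6-dien-1-one (germacrane numbering: 1(10)E,4Z-dien-6-one)
Conditions: PhMe (0.01 M, degassed), silylated sealed tube, 185 °C
Reagents that add atoms: none
Why: Homolysis of the strained central C1–C4 bond of the bicyclo[2.2.0]hexane gives a cyclohexane-1,4-diyl that relaxes from boat to chair and then loses the C5–C10 bond by β-scission, so that C1=C10 and C4=C5 form and the six-membered ring opens into the ten-membered one; the closest known reaction type is the thermal cycloreversion of cis,anti,cis cyclobutene–cyclohexenone photoadducts (photo-thermal alkene metathesis). The ten-membered ring is not closed by bond formation but appears by ring expansion (two-bond fragmentation across the shared C5–C10 bond), which avoids the entropy and transannular strain of a cyclisation. No stereocentre is made: C1, C4, C5 and C10 become trigonal and C8 is untouched. Three selectivities are needed. Cleavage of C5–C10 rather than C2–C3 is secured by the quaternary C10 and the C6 carbonyl, which weaken that bond and turn it into a conjugated enone. E geometry at C1=C10 follows from the anti ring fusion, and the chair diyl inverts only the terminus that ends in conjugation, so the isolable ten-membered product should be the 1(10)E,4Z dienone, as in the closely related 3-methylcyclohexenone/1-methylcyclobutene series. The 4Z geometry also protects the product, because an E,Z-1,5-diene cannot reach the chair Cope transition state that consumes the E,E isomer at this temperature; the geometry is corrected under mild conditions in steps 7 and 8.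

Step 7
Reactants: 8 (2Z,6E,9S)-9-[(tert-butyldimethylsilyl)oxy]-3,7-dimethylcyclodeca-2,6-dien-1-one
Product: 9 (6E,9S)-9-[(tert-butyldimethylsilyl)oxy]-3,7-dimethyl-3-(trimethylstannyl)cyclodec-6-en-1-one (C3 epimers)
Conditions: Me3SnLi (from Me3SnSnMe3 and MeLi), THF, −78 °C; MeOH
Reagents that add atoms: trimethylstannyllithium ([Li][Sn](C)(C)C)
Why: Conjugate addition of the soft stannyl anion to the Z enone; silyl ether and isolated alkene are inert. The new C4 centre is temporary.

Step 8
Reactants: 9 (6E,9S)-9-[(tert-butyldimethylsilyl)oxy]-3,7-dimethyl-3-(trimethylstannyl)cyclodec-6-en-1-one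
Product: 10 (2E,6E,9S)-9-[(tert-butyldimethylsilyl)oxy]-3,7-dimethylcyclodeca-2,6-dien-1-one
Conditions: CrO3·2C5H5N, CH2Cl2, 0 °C
Reagents that add atoms: none
Why: Oxidative destannylation of the β-stannyl ketone regenerates the enone; elimination should take place from the ring conformer with C3 anti to C6, which is how ten-membered 4Z-germacradien-6-ones are known to be corrected to the 4E isomers. The product is kept below about 40 °C from here on because (E,E)-cyclodeca-1,5-dienes undergo Cope rearrangement.

Step 9
Reactants: 11 ethyl bromopyruvate
Product: 12 ethyl 3-acetoxy-2-oxopropanoate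
Conditions: KOAc, 18-crown-6 (5 mol %), MeCN, 0 °C to rt
Reagents that add atoms: potassium acetate (CC(=O)[O-].[K+])
Why: SN2 displacement of the activated α-keto bromide by acetate; it puts the C13 acetate in place before the fragment is joined.

Step 10
Reactants: 10 (2E,6E,9S)-9-[(tert-butyldimethylsilyl)oxy]-3,7-dimethylcyclodeca-2,6-dien-1-one; 12 ethyl 3-acetoxy-2-oxopropanoate
Product: 15 ethyl (2Z)-3-acetoxy-2-[(3E,7E,10S)-10-[(tert-butyldimethylsilyl)oxy]-4,8-dimethyl-2-oxocyclodeca-3,7-dien-1-ylidene]propanoate, via aldol adduct 13 (not isolated), via tertiary mesylate 14 (not isolated)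
Conditions: LiN(i-Pr)2, THF, −78 °C; 12, −78 °C; MsCl, Et3N, −78 to 0 °C
Reagents that add atoms: none
Why: Aldol condensation: kinetic deprotonation at C7 (the only enolisable α-position, C5 being vinylic), addition to the very electrophilic keto group of 12, then mesylation and E1cB elimination through the C6 enolate, which fixes the alkene position at C7=C11. The Z isomer (ester beside C6) is expected because the flat ester can stay conjugated next to the twisted C6 carbonyl while the smaller CH2OAc faces the C8 centre. Any E isomer is removed in step 11, where it closes onto O8.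

Step 11
Reactants: 15 ethyl (2Z)-3-acetoxy-2-[(3E,7E,10S)-10-[(tert-butyldimethylsilyl)oxy]-4,8-dimethyl-2-oxocyclodeca-3,7-dien-1-ylidene]propanoate
Product: 16 ethyl (2Z)-3-acetoxy-2-[(3E,7E,10S)-10-hydroxy-4,8-dimethyl-2-oxocyclodeca-3,7-dien-1-ylidene]propanoate
Conditions: HF·pyridine, pyridine, THF, 0 °C
Reagents that add atoms: none
Why: Fluoride-driven cleavage of the secondary silyl ether under buffered conditions that spare the acetate, the enoate and the acid-sensitive 1,5-diene. In the Z isomer the ester is out of reach of O8, so the hydroxy ketone is stable.

Step 12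
Reactants: 16 ethyl (2Z)-3-acetoxy-2-[(3E,7E,10S)-10-hydroxy-4,8-dimethyl-2-oxocyclodeca-3,7-dien-1-ylidene]propanoate
Product: 18 (6R,8S)-13-acetoxy-8-hydroxygermacra-1(10)E,4E,7(11)-trien-12,6-olide, via syn-diol ester 17 (not isolated)
Conditions: Et2BOMe, THF/MeOH (4:1), −78 °C; NaBH4, −78 °C; AcOH; MeOH (evaporate); silica gel, CH2Cl2, rt
Reagents that add atoms: none
Why: Narasaka–Prasad reduction: boron ties O8 to the C6 carbonyl in a six-membered chelate that is flat because C7 is trigonal, and hydride adds from the face opposite to C9 (the side not covered by the ring chain), giving the 1,3-syn diol and thereby C6. The (Z)-γ-hydroxy enoate then lactonises onto O6 with loss of ethanol.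

Step 13
Reactants: 19 methyl (S)-2-methylglycidate
Product: 20 potassium (S)-2-methyloxirane-2-carboxylate
Conditions: KOSiMe3, THF, 0 °C to rt
Reagents that add atoms: potassium trimethylsilanolate (C[Si](C)(C)[O-].[K+])
Why: Anhydrous ester cleavage by silanolate gives the potassium carboxylate without exposing the epoxide to aqueous acid; the quaternary stereocentre is not involved.

Step 14
Reactants: 18 (6R,8S)-13-acetoxy-8-hydroxygermacra-1(10)E,4E,7(11)-trien-12,6-olide; 20 potassium (S)-2-methyloxirane-2-carboxylate
Product: 22 (6R,8S)-13-acetoxy-8-[(2S)-2-methyloxirane-2-carbonyloxy]germacra-1(10)E,4E,7(11)-trien-12,6-olide, via mixed anhydride 21 (not isolated)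
Conditions: 20, 2,4,6-Cl3C6H2COCl, THF, 0 °C; then 18, DMAP, Et3N, PhMe, rt
Reagents that add atoms: none
Why: Yamaguchi esterification through the mixed anhydride and the acyl-DMAP ion; the amine bases are too weak to remove the γ-hydrogen at C6, and neither stereocentre is touched.

Step 15
Reactants: 22 (6R,8S)-13-acetoxy-8-[(2S)-2-methyloxirane-2-carbonyloxy]germacra-1(10)E,4E,7(11)-trien-12,6-olide
Product: 23 (1R,4R,5R,6S,8S,10R)-13-acetoxy-1,10:4,5-diepoxy-8-[(2S)-2-methyloxirane-2-carbonyloxy]germacr-7(11)-en-12,6-olide (target)
Conditions: DMDO (2.5 equiv, acetone solution), acetone, −20 to 0 °C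
Reagents that add atoms: dimethyldioxirane (CC1(C)OO1)
Why: Electrophilic epoxidation of the two electron-rich trisubstituted E alkenes by a neutral dioxirane, which leaves the electron-poor butenolide alkene untouched and produces no acid that could trigger transannular cyclisation. At C4=C5 the C15 methyl forces H6 into the alkene plane (A(1,3) strain) and C7 lies on the inner face, so the oxidant enters on the side of O6 and gives the threo (4R,5R) epoxide. C1=C10 is attacked on its outer face in the crossed-diene conformer usual for germacranolides, giving (1R,10R).

## Compound list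

1 | hepta-1,6-dien-4-ol | C=CCC(O)CC=C | starting material
2 | tert-butyl(hepta-1,6-dien-4-yloxy)dimethylsilane | C=CCC(O[Si](C)(C)C(C)(C)C)CC=C | intermediate
3 | 4-[(tert-butyldimethylsilyl)oxy]heptane-2,6-dione | CC(=O)CC(O[Si](C)(C)C(C)(C)C)CC(C)=O | intermediate
4 | (S)-5-[(tert-butyldimethylsilyl)oxy]-3-methylcyclohex-2-en-1-one | O=C1C[C@@H](O[Si](C)(C)C(C)(C)C)CC(C)=C1 | intermediate
5 | methylenecyclobutane | C=C1CCC1 | starting material
6 | 1-methylcyclobutene | CC1=CCC1 | intermediate
7 | cis,anti,cis-(9S)-9-[(tert-butyldimethylsilyl)oxy]-1,5-dimethyltricyclo[4.4.0.0(2,5)]decan-7-one, cyclobutane anti to the silyloxy group | O=C1C[C@@H](O[Si](C)(C)C(C)(C)C)C[C@]2(C)[C@H]3CC[C@@]3(C)[C@H]12 | intermediate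
8 | (2Z,6E,9S)-9-[(tert-butyldimethylsilyl)oxy]-3,7-dimethylcyclodeca-2,6-dien-1-one | C1[C@@H](O[Si](C)(C)C(C)(C)C)C/C(C)=C/CC/C(C)=C\C1=O | intermediate
9 | (6E,9S)-9-[(tert-butyldimethylsilyl)oxy]-3,7-dimethyl-3-(trimethylstannyl)cyclodec-6-en-1-one (C3 epimers) | C1[C@@H](O[Si](C)(C)C(C)(C)C)C/C(C)=C/CCC(C)([Sn](C)(C)C)CC1=O | intermediate
10 | (2E,6E,9S)-9-[(tert-butyldimethylsilyl)oxy]-3,7-dimethylcyclodeca-2,6-dien-1-one | C1[C@@H](O[Si](C)(C)C(C)(C)C)C/C(C)=C/CC/C(C)=C/C1=O | intermediate
11 | ethyl bromopyruvate | CCOC(=O)C(=O)CBr | starting material
12 | ethyl 3-acetoxy-2-oxopropanoate | CCOC(=O)C(=O)COC(C)=O | intermediate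
13 | ethyl 3-acetoxy-2-hydroxy-2-[(3E,7E,10S)-10-[(tert-butyldimethylsilyl)oxy]-4,8-dimethyl-2-oxocyclodeca-3,7-dien-1-yl]propanoate (aldol adduct, formed as its lithium alkoxide; C7 and C11 not defined) | O=C1/C=C(C)/CC/C=C(C)/C[C@H](O[Si](C)(C)C(C)(C)C)C1C(O)(COC(C)=O)C(=O)OCC | intermediate
14 | tertiary methanesulfonate of 13 | O=C1/C=C(C)/CC/C=C(C)/C[C@H](O[Si](C)(C)C(C)(C)C)C1C(OS(C)(=O)=O)(COC(C)=O)C(=O)OCC | intermediate
15 | ethyl (2Z)-3-acetoxy-2-[(3E,7E,10S)-10-[(tert-butyldimethylsilyl)oxy]-4,8-dimethyl-2-oxocyclodeca-3,7-dien-1-ylidene]propanoate | CCOC(=O)/C(COC(C)=O)=C1\C(=O)/C=C(C)/CC/C=C(C)/C[C@@H]1O[Si](C)(C)C(C)(C)C | intermediate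
16 | ethyl (2Z)-3-acetoxy-2-[(3E,7E,10S)-10-hydroxy-4,8-dimethyl-2-oxocyclodeca-3,7-dien-1-ylidene]propanoate | CCOC(=O)/C(COC(C)=O)=C1\C(=O)/C=C(C)/CC/C=C(C)/C[C@@H]1O | intermediate
17 | ethyl (2Z)-3-acetoxy-2-[(2R,3E,7E,10S)-2,10-dihydroxy-4,8-dimethylcyclodeca-3,7-dien-1-ylidene]propanoate (syn-diol ester) | CCOC(=O)/C(COC(C)=O)=C1\[C@H](O)/C=C(C)/CC/C=C(C)/C[C@@H]1O | intermediate
18 | (6R,8S)-13-acetoxy-8-hydroxygermacra-1(10)E,4E,7(11)-trien-12,6-olide | CC(=O)OCC1=C2[C@@H](O)C/C(C)=C/CC/C(C)=C/[C@H]2OC1=O | intermediate
19 | methyl (S)-2-methylglycidate | COC(=O)[C@]1(C)CO1 | starting material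
20 | potassium (S)-2-methyloxirane-2-carboxylate | [K+].[O-]C(=O)[C@]1(C)CO1 | intermediate
21 | (S)-2-methyloxirane-2-carboxylic 2,4,6-trichlorobenzoic anhydride | O=C(OC(=O)[C@]1(C)CO1)c1c(Cl)cc(Cl)cc1Cl | intermediate
22 | (6R,8S)-13-acetoxy-8-[(2S)-2-methyloxirane-2-carbonyloxy]germacra-1(10)E,4E,7(11)-trien-12,6-olide | CC(=O)OCC1=C2[C@@H](OC(=O)[C@]3(C)CO3)C/C(C)=C/CC/C(C)=C/[C@H]2OC1=O | intermediate
23 | (1R,4R,5R,6S,8S,10R)-13-acetoxy-1,10:4,5-diepoxy-8-[(2S)-2-methyloxirane-2-carbonyloxy]germacr-7(11)-en-12,6-olide | CC(=O)OCC1=C2[C@@H](OC(=O)[C@]3(C)CO3)C[C@@]3(C)O[C@@H]3CC[C@@]3(C)O[C@@H]3[C@H]2OC1=O | target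

## Step count and least certain steps

Total step count: 15. Longest linear sequence: 12 steps (1, 2, 3, 5, 6, 7, 8, 10, 11, 12, 14, 15).

**Step 6 (key step).** The most likely failures are β-elimination of the silanol from the β-silyloxy ketone at 185 °C and slow Cope rearrangement of the product on prolonged heating, because the substrate has acidic C7 hydrogens next to a leaving group and the product is still a 1,5-diene. The fallback sets out from 7 and comes back at 8. The ketone is first reduced (NaBH4, MeOH, 0 °C) to the tricyclic carbinol F1, which has no enolisable position beside the silyl ether. Thermolysis of F1 under the same regime should give the cyclodecadienol F2 by the same diyl course. Oxidation with Dess–Martin periodinane (NaHCO3, CH2Cl2, 0 °C) returns 8.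

**Step 10.** The most likely failure is poor control of the C7=C11 geometry in the E1cB elimination, with loss of material as the E isomer, because the two groups on C11 differ little in size. Retro-aldol of the alkoxide before mesylation is the second risk. The fallback sets out from 10 and comes back at 18. It closes the lactone before the alkene is made, so the ring fixes the geometry.
- The aldol adduct 13 is isolated after an acetic acid quench at −78 °C.
- Reduction of the C6 ketone (NaBH4, CeCl3·7H2O, MeOH, −40 °C) gives the diol ester F3, which lactonises to the α-hydroxy lactone F4.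
- Dehydration with SOCl2 and pyridine (−20 °C) gives the butenolide silyl ether F5, and HF·pyridine then gives 18.
- In this variant C6 is set without the chelate, so the C6 epimers would have to be separated at F4.

**Step 3.** The most likely failures are erosion of enantioselectivity by the silyloxy substituent, which is a new substituent type for this aldolisation, and β-elimination followed by aromatisation to 3-methylphenol under amine/acid catalysis. The fallback sets out from 3 and comes back at 4. Cyclisation with pyrrolidine and AcOH (PhMe, rt) gives the racemic enone F6, which is resolved by preparative chromatography on a chiral stationary phase; the (S)-enantiomer is 4.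

**Step 8 (with step 7).** The most likely failures are re-formation of the Z enone or protodestannylation without oxidation, because the outcome depends on the ring conformer from which tin and hydrogen leave. The fallback sets out from 8 and comes back at 10. Conjugate addition of benzeneselenolate (PhSeSePh, NaBH4, EtOH, 0 °C) gives the β-seleno ketone F7. Oxidation with H2O2 and pyridine (CH2Cl2, 0 °C) gives the selenoxide F8, whose syn elimination towards the acidic C5 hydrogen at 0 °C should give the E enone 10.

**Step 15.** The most likely failure is attack on the wrong face of C1=C10, because with C7 trigonal the ring may populate a second conformer. Attack at C4=C5 is locally controlled and is less at risk. The fallback sets out from 22 and comes back at 23. It replaces substrate control by reagent control: a Shi epoxidation (fructose-derived ketone of the matching enantiomeric series, KHSO5, K2CO3 buffer, MeCN/dimethoxymethane, 0 °C) lets the chiral dioxirane select the ring conformer that presents the required outer faces.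

## Further compounds

F1 | step 6 | cis,anti,cis-(9S)-9-[(tert-butyldimethylsilyl)oxy]-1,5-dimethyltricyclo[4.4.0.0(2,5)]decan-7-ol (C7 epimers) | OC1C[C@@H](O[Si](C)(C)C(C)(C)C)C[C@]2(C)[C@H]3CC[C@@]3(C)[C@H]12
F2 | step 6 | (2Z,6E,9S)-9-[(tert-butyldimethylsilyl)oxy]-3,7-dimethylcyclodeca-2,6-dien-1-ol (C1 epimers) | C1[C@@H](O[Si](C)(C)C(C)(C)C)C/C(C)=C/CC/C(C)=C\C1O
F3 | step 10 | ethyl 3-acetoxy-2-hydroxy-2-[(3E,7E,10S)-2-hydroxy-10-[(tert-butyldimethylsilyl)oxy]-4,8-dimethylcyclodeca-3,7-dien-1-yl]propanoate (C6 as in 18; C7 and C11 not defined) | CCOC(=O)C(O)(COC(C)=O)C1[C@H](O)/C=C(C)/CC/C=C(C)/C[C@@H]1O[Si](C)(C)C(C)(C)C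
F4 | step 10 | 13-acetoxy-11-hydroxy-8-[(tert-butyldimethylsilyl)oxy]germacra-1(10)E,4E-dien-12,6-olide (C6 and C8 as in 18; C7 and C11 not defined) | CC(=O)OCC1(O)C2[C@@H](O[Si](C)(C)C(C)(C)C)C/C(C)=C/CC/C(C)=C/[C@H]2OC1=O
F5 | step 10 | (6R,8S)-13-acetoxy-8-[(tert-butyldimethylsilyl)oxy]germacra-1(10)E,4E,7(11)-trien-12,6-olide | CC(=O)OCC1=C2[C@@H](O[Si](C)(C)C(C)(C)C)C/C(C)=C/CC/C(C)=C/[C@H]2OC1=O
F6 | step 3 | racemic 5-[(tert-butyldimethylsilyl)oxy]-3-methylcyclohex-2-en-1-one | O=C1CC(O[Si](C)(C)C(C)(C)C)CC(C)=C1
F7 | step 8 | (6E,9S)-9-[(tert-butyldimethylsilyl)oxy]-3,7-dimethyl-3-(phenylselanyl)cyclodec-6-en-1-one (C3 epimers) | C1[C@@H](O[Si](C)(C)C(C)(C)C)C/C(C)=C/CCC(C)([Se]c2ccccc2)CC1=O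
F8 | step 8 | (6E,9S)-9-[(tert-butyldimethylsilyl)oxy]-3,7-dimethyl-3-(phenylseleninyl)cyclodec-6-en-1-one (C3 epimers) | C1[C@@H](O[Si](C)(C)C(C)(C)C)C/C(C)=C/CCC(C)([Se](=O)c2ccccc2)CC1=O
F0 | step 15 | none | none
A1 | alternative 1 | ten-membered (E,E)-diene butenolide with C2 bis(phenylsulfonyl), C8 methoxymethyl ether and C13 silyl ether | CC(C)(C)[Si](C)(C)OCC1=C2[C@@H](OCOC)C/C(C)=C/C(S(=O)(=O)c3ccccc3)(S(=O)(=O)c3ccccc3)C/C(C)=C/[C@H]2OC1=O
A2 | alternative 2 | ten-membered (E)-cyclodecenone with C8 tert-butyl ether and C4,C5 acetonide | C1[C@@H](OC(C)(C)C)C/C(C)=C/CC[C@@]2(C)OC(C)(C)O[C@H]2C1=O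
A3 | alternative 3 | ten-membered 4,5-epoxy-1(10)E-ene butenolide, bis-silyl ether | CC(C)(C)[Si](C)(C)OCC1=C2[C@@H](O[Si](C)(C)C(C)(C)C)C/C(C)=C/CC[C@@]3(C)O[C@@H]3[C@H]2OC1=O
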